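Two constants can be read from the earlier runs, and we build the flask from them. D reacts with dissolved Z, which comes from the gas L, to give X and Q; Q can bind Z as E, Z can turn into J, and X into G.

common to all: L 1.1 mM (held)

| flask | D | remark | time |
|---|---|---|---|
| elm | 0.011 M | run made earlier |  |
| maple | 0.026 M | run made earlier |  |
| flask | 0.017 M |  | 4.0 d |

| run | time / d | D / % | X / % |
|---|---|---|---|
| elm | 0.208 | 91 | 7 |
| elm | 0.625 | 71 | 20 |
| elm | 1.04 | 56 | 34 |
| elm | 1.67 | 38 | 47 |
| elm | 2.50 | 23 | 64 |
| maple | 0.500 | 84 | 10 |
| maple | 1.04 | 75 | 23 |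
| maple | 1.25 | 64 | 28 |
| maple | 2.08 | 51 | 41 |
| maple | 2.50 | 40 | 51 |

(scatter of a reading: 2 percentage points)

- at the start none of Z is dissolved
- steps under discussion: Z <-> J; Z + Q <-> E; D + Z -> Q + X; L <-> Z; X <-> G
- the earlier runs do not show how much of Z is bound; that part of a forecast is a guess

- part of the D that has reacted at 4.0 d
- share of free Z in free Z and E together, at 4.0 d

We write the time to reach a given point as base × [ln(D charged / D left) + (D used) / brake]. The zero of our scale is a flask in which the charge makes no difference: the main step by itself, with Z at a steady level, a pseudo-first-order decay. The last readings of elm and maple, with their scatter, give a base of 1.18 d and a brake of 0.0129 M, the amount of D used that costs one extra base of time.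

With the base by itself, our flask reacts 96.7% of its D by 4.0 d. Adding the brake, solved by one round of substitution, lowers this to 89.4%, a drop of 7.3 percentage points. The rest acts past D: elm's last reading leaves 13.0% as neither D nor X, which we read as G; that step takes X, not D, so our number stays. For the share we can only guess: if E holds as much as the D used and free Z stands at 1.1 mM, it is 6.75%.

The forecast gives 85% and 35%, reasoning that “much of Z may sit as E”.

The flask gives 91.2% and 5.41%.

    Z ⇌ J (K = 50.2, k = 0.0716 h⁻¹)
    Z + Q ⇌ E, settled at all times (K = 4.20 × 10⁶ L mol⁻¹)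
    D + Z → Q + X (k = 40.3 L mol⁻¹ h⁻¹)
    L ⇌ Z, rate k4*(csat - [Z]) (kL = 0.792 h⁻¹)
    X ⇌ G (K = 0.240, k = 0.0373 h⁻¹)

Given the 8.8% of D left in this flask, base and brake return 4.27 d against the actual 4.0 d. A neighbour flask charged with 0.068 M of D, with 49.6% left at 4.00 d, returns 3.96 d. Our flask has not come to rest at 4.0 d. By 40.0 d the D used goes from 91.2% to 100%, X from 73.9% to 80.6%, G from 17.3% to 19.4%, E from 0.0155 M to 0.0170 M, and J from 0.00407 M to 0.0386 M.

All runs are simulated on assumed constants; the scatter is artificial.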